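**Assumptions and conventions**
- Isoflavan numbering is used: ring C = O1, C2, C3, C4; ring A = C4a to C8a; ring B = C1' to C6'. "Prenyl" = 3-methylbut-2-en-1-yl; "chroman" = 3,4-dihydro-2H-chromene.
- The target SMILES corresponds to (3R). The same spatial arrangement at C3 is named S in acid 5 and aldehyde 7 because the substituent priorities change.
- Assumption for step 3: the antipode of the spiro phosphine-oxazoline ligand (SIPHOX) is chosen so that hydrogen is delivered to the face giving (S)-5. The sense of induction is to be verified on 5 before material is carried on. BArF = tetrakis[3,5-bis(trifluoromethyl)phenyl]borate, cod = 1,5-cyclooctadiene.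

## The problem

Target 25 is an isoflavan: ring A is fused to the oxygen heterocycle ring C, and C3 of ring C carries the aryl ring B. C3 is the only stereocentre (R). With no second centre to relay chirality, it has to be set by a catalyst or reagent, and afterwards it is safe only while its hydrogen is not alpha to a carbonyl group. Ring A is a fully differentiated phloroglucinol (5-OMe, 7-OH, 8-CHO, O1 at C8a). The formyl group therefore has to enter at C8 and not at the electronically similar C6, and exactly one of two ether oxygens has to end up free. Ring B carries four adjacent substituents: C3 at C1', hydroxyl at C2', prenyl at C3' and hydroxyl at C4'. The prenyl group lies between two oxygens, the position that direct prenylation of a resorcinol reaches least reliably. The fragile features are the prenyl alkene (hydrogenation, acid, electrophiles), the ortho-prenylphenol (acid closes it to a dimethylchroman), the electron-rich rings and the salicylaldehyde unit of ring A. The feature that opens the route is the C1'–C4' array itself. C2'(O), C1', C6' and C5' map onto a vinylketene, and C3'(prenyl) and C4'(O) onto a prenyl-bearing ynol ether. Ring B can thus be grown on an enantiopure chroman instead of being coupled to it.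

## Retrosynthesis

**Ring A finishing (25 ⇒ 24 ⇒ 23 ⇒ 21).** The two O–Si bonds of 24, the 7-O–CH3 bond of 23 and the C8–CHO bond are cut in turn, leading back to the bis-silyl dimethoxy isoflavan 21. Placing these cuts last keeps the aldehyde and free phenols away from the strong base and the light used earlier, and lets ring A start as a commercial dimethoxy aldehyde. Compound 21 lacks the aldehyde and has two equivalent-type methyl ethers. The forward steps must formylate C8 and not C6 or ring B, and then cleave only the methyl ether that chelates with the new aldehyde.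

**Phenol protection (21 ⇒ 20).** The 2'-O–Si bond is cut. A free 2'-phenol would leave ring B competitive in the formylation and would sit next to the prenyl group under acidic conditions. One silylation removes both risks, and the final fluoride step removes both silyl groups together.

**Ring B (20 ⇒ 10 + 15).** Four ring bonds are cut: C5'–C6', C2'–C3', C4'–C5' and C1'–C2'. This returns diazoketone 10 and siloxyalkyne 15. The neighbouring cut, C3–C1' (aryl coupling to a chroman), would need a prenylated, differentially protected resorcinol nucleophile or electrophile, and a stereoselective C–C coupling at a secondary carbon. The benzannulation instead fixes the oxygen/prenyl/oxygen sequence by the polarity of its partners and leaves the two oxygens distinguishable. The precursors contain no ring B at all. The forward cascade must proceed with one orientation and must not touch C3 or the prenyl alkene.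

**Diazoketone (10 ⇒ 8 ⇒ 6).** The C=N2 bond is cut (diazo transfer through diketone 9), then the C=C bond (Wittig olefination of aldehyde 7, made in the flask from alcohol 6). Acylation of diazomethane with an unsaturated acid chloride is avoided because dipolar cycloaddition competes. Alcohol 6 is a simple chroman with the stereocentre in place. The forward steps must not enolise 7, whose C3–H is alpha to the carbonyl and beta to an aryloxy leaving group.

**Stereocentre and ring C (6 ⇒ 5 ⇒ 4 ⇒ 3 ⇒ 1 + 2).** The C3–H and C4–H bonds are cut (asymmetric hydrogenation of acid 4 to acid 5), then the oxidation level is adjusted (4 from aldehyde 3), then O1–C2 and C3–C4 are cut (3 from salicylaldehyde 1 and acrolein 2). Hydrogenation of the free acid is chosen over the aldehyde or ester because the carboxylate is the directing group for which high enantioselectivity is established on 2H-chromene-3-carboxylic acids. The price is one oxidation and one reduction.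

**Siloxyalkyne (15 ⇒ 13 ⇒ 11 + 12).** The O–Si and C(sp)–O bonds are cut (ynolate 14 from terminal alkyne 13), then the propargylic C–C bond (13 from prenyl bromide 11 and ethynylmagnesium bromide 12). Oxygenation of an acetylide is shorter than homologation of an ester. The forward steps must couple at the primary end of the prenyl unit and must not isomerise the skipped enyne.

## Roads not taken

Alternative 1: Ring C is cut at C3–C4 and at the acyl C2–O1 bond. The arylacetic acid A2 (ring B with both phenols as methoxymethyl ethers) is activated with pivaloyl chloride and a chiral isothiourea. It then adds through its alpha carbon to the ortho-quinone methide A4, released by Cs2CO3 from sulfone A3, and closes to lactone A1.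
- Merits: the route is convergent, and the C3 centre and ring C arise in one catalytic C–C bond-forming step.
- Weak points: in A1, C3 is both benzylic and alpha to an aryl ester carbonyl, the most epimerisable situation possible. The C2 carbonyl must still be taken down to a methylene by reductive opening and re-etherification. A2 needs a prenyl group placed between two oxygens on a preformed arene, so the ring B regiochemistry is moved and not solved. The final acetal removal needs acid next to an ortho-prenylphenol.
- Comparison: Alternative 1 is clearly more convergent, and its longest line is probably no longer than the present one. The chosen plan sets against it a C3 centre that is never alpha to a carbonyl after step 5 and a ring B pattern dictated by mechanism.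

Alternative 2: The cuts are C3–C1' and, temporarily, C4–O2'. Chromene A6 and iodophenol A7 are joined by oxyarylation under Pd(OAc)2, a chiral bisphosphine and Ag2CO3 to the cis-fused pterocarpan A5. Reductive cleavage of its benzylic C4–O bond would then give compound 20 of the present route.
- Merits: this is the shortest way to the isoflavan skeleton, the cis fusion is automatic, and A6 is only two or three steps from 1.
- Weak points: enantiocontrol in this oxyarylation manifold is poorly developed, since the cationic palladium pathway gives the ligand little grip. The C4–O cleavage cannot use catalytic hydrogenolysis because of the prenyl group, so it needs dissolving-metal or acidic silane conditions on a sensitive substrate. A7 again requires regioselective prenylation and iodination of a resorcinol.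
- Comparison: if the asymmetric step worked, this road would reach 20 in fewer steps than steps 1–9. The chosen plan sets against it a hydrogenation with precedent on exactly this substrate class and a ring B that cannot come out as a regioisomer.

Alternative 3: The cuts are C4–C4a and C2–O1. The symmetric 2,6-dihydroxy-4-methoxybenzaldehyde A9 would add through a free ring carbon to the methylene of 2-arylacrolein A10 under a BINOL-derived phosphoric acid. Enantioselective protonation at C3 and lactol closure would give A8.
- Merits: ring A carries its final substitution from the first step, and the symmetry of A9 removes the C6/C8 question. In this respect the road is better than the chosen plan, which spends steps 10–13 on ring A and relies on steric bias for C8.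
- Weak points: A9 is a deactivated, hydrogen-bonded nucleophile. The stereocentre is created by protonation and then sits alpha to a masked aldehyde, because A8 equilibrates with its open form. The lactol must be deoxygenated with acid and silane beside an aryl aldehyde, acetals and a prenyl group. A10 again presupposes a regiodefined prenylated ring B.
- Comparison: the chosen plan sets against the shorter ring A sequence a configurationally secure C3 and an unambiguous ring B.

Key step: step 9

## Route

Step 1
Reactants: 1 2-hydroxy-4,6-dimethoxybenzaldehyde; 2 acrolein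
Product: 3 5,7-dimethoxy-2H-chromene-3-carbaldehyde
Conditions: K2CO3, 1,4-dioxane, reflux
Reagents that add atoms: none
Why: Domino oxa-Michael addition of the phenoxide to acrolein, intramolecular aldol addition and dehydration, a standard chromene synthesis from salicylaldehydes, forms O1–C2 and C3–C4 in one operation; no stereocentre is formed.

Step 2
Reactants: 3 5,7-dimethoxy-2H-chromene-3-carbaldehyde
Product: 4 5,7-dimethoxy-2H-chromene-3-carboxylic acid
Conditions: NaClO2, NaH2PO4, 2-methyl-2-butene (excess), t-BuOH/H2O, rt
Reagents that add atoms: sodium chlorite, [Na+].[O-]Cl=O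
Why: Pinnick oxidation of an unsaturated aldehyde; the alkene scavenger in large excess keeps hypochlorous acid away from the electron-rich ring and the ring double bond.

Step 3
Reactants: 4 5,7-dimethoxy-2H-chromene-3-carboxylic acid
Product: 5 (3S)-5,7-dimethoxychroman-3-carboxylic acid
Conditions: H2 (6 atm), [Ir(cod)(SIPHOX)]BArF (1 mol %), Cs2CO3 (0.5 equiv), MeOH, 45 °C; then aq. HCl
Reagents that add atoms: none
Why: Carboxylate-directed asymmetric hydrogenation of a trisubstituted alpha,beta-unsaturated acid; the carboxylate binds iridium and the chiral spiro phosphine-oxazoline pocket selects the face of C3=C4 that receives hydrogen, which sets C3; 2H-chromene-3-carboxylic acids are an established substrate class for these catalysts.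

Step 4
Reactants: 5 (3S)-5,7-dimethoxychroman-3-carboxylic acid
Product: 6 [(3R)-5,7-dimethoxychroman-3-yl]methanol
Conditions: BH3·THF, THF, 0 °C to rt; then MeOH
Reagents that add atoms: none
Why: Chemoselective borane reduction of a carboxylic acid through acyloxyboranes; no enolisable carbonyl species persists, so C3 is retained and its descriptor changes only through the priority rules.

Step 5
Reactants: 6 [(3R)-5,7-dimethoxychroman-3-yl]methanol
Product: 8 (3E)-4-[(3R)-5,7-dimethoxychroman-3-yl]but-3-en-2-one, via aldehyde 7 (not isolated)
Conditions: Dess–Martin periodinane, NaHCO3, CH2Cl2, 0 °C to rt; then Ph3P=CHC(O)CH3, rt to 40 °C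
Reagents that add atoms: 1-(triphenylphosphoranylidene)propan-2-one, CC(=O)C=P(c1ccccc1)(c1ccccc1)c1ccccc1
Why: Buffered Dess–Martin oxidation followed in the same flask by Wittig olefination with a ketone-stabilised ylide, which is E-selective; aldehyde 7, whose C3–H is alpha to the carbonyl and beta to an aryloxy leaving group, is neither isolated nor exposed to a base stronger than the ylide.

Step 6
Reactants: 8 (3E)-4-[(3R)-5,7-dimethoxychroman-3-yl]but-3-en-2-one
Product: 10 (3E)-1-diazo-4-[(3R)-5,7-dimethoxychroman-3-yl]but-3-en-2-one, via trifluoroacetyl diketone 9 (not isolated)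
Conditions: LiN(SiMe3)2, THF, −78 °C; CF3CO2CH2CF3; then 4-AcNHC6H4SO2N3, Et3N, H2O, MeCN, rt
Reagents that add atoms: 4-acetamidobenzenesulfonyl azide, CC(=O)Nc1ccc(cc1)S(=O)(=O)N=[N+]=[N-]; 2,2,2-trifluoroethyl trifluoroacetate, O=C(OCC(F)(F)F)C(F)(F)F (supplies the trifluoroacetyl group of 9 only, which is lost again)
Why: Detrifluoroacetylative diazo transfer: kinetic deprotonation of the methyl group, Claisen trifluoroacetylation to activate it, then Regitz diazo transfer in which the trifluoroacetyl group leaves on the sulfonamide; this is the standard entry to alpha,beta-unsaturated diazomethyl ketones, and the low temperature favours the methyl over the gamma hydrogen at C3.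

Step 7
Reactants: 11 prenyl bromide; 12 ethynylmagnesium bromide
Product: 13 5-methylhex-4-en-1-yne
Conditions: CuCl (5 mol %), THF, 0 to 50 °C
Reagents that add atoms: none
Why: Copper-catalysed alkynyl–allyl coupling at the unhindered primary terminus of the prenyl unit gives the skipped enyne; the volatile product is carried on as a distilled concentrate.

Step 8
Reactants: 13 5-methylhex-4-en-1-yne
Product: 15 triisopropyl[(5-methylhex-4-en-1-yn-1-yl)oxy]silane, via lithium ynolate 14 (not isolated)
Conditions: n-BuLi, THF, −78 °C; t-BuOOLi (from t-BuOOH and LiN(SiMe3)2), −78 to 0 °C; then i-Pr3SiOSO2CF3, −78 to 0 °C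
Reagents that add atoms: tert-butyl hydroperoxide, CC(C)(C)OO; triisopropylsilyl trifluoromethanesulfonate, CC(C)[Si](OS(=O)(=O)C(F)(F)F)(C(C)C)C(C)C
Why: Electrophilic oxygenation of the lithium acetylide by lithium tert-butyl peroxide gives the ynolate, which the bulky silyl triflate traps on oxygen, the established oxygenation route to triisopropylsilyl ynol ethers; one equivalent of base at −78 °C removes only the acetylenic hydrogen.

Step 9
Reactants: 10 (3E)-1-diazo-4-[(3R)-5,7-dimethoxychroman-3-yl]but-3-en-2-one; 15 triisopropyl[(5-methylhex-4-en-1-yn-1-yl)oxy]silane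
Product: 20 (3R)-2'-hydroxy-5,7-dimethoxy-3'-prenyl-4'-(triisopropylsilyloxy)isoflavan, via vinylketene 16 (not isolated), via vinylcyclobutenone 17 (not isolated), via dienylketene 18 (not isolated), via cyclohexadienone 19 (not isolated)
Conditions: hν (300 nm lamps, Pyrex), 15 (1.5 equiv), degassed ClCH2CH2Cl, rt; then 80 °C
Reagents that add atoms: none
Why: Light at 300 nm, absorbed by the unsaturated diazoketone and not by ring A, expels dinitrogen with migration of the alkenyl group (Wolff rearrangement, C5'–C6') to give vinylketene 16. The electrophilic ketene carbonyl carbon bonds to the nucleophilic, prenyl-bearing carbon of 15 (C2'–C3') and the ketene alpha carbon to the silyloxy-bearing carbon (C4'–C5'), a regiospecific [2+2] cycloaddition to cyclobutenone 17. Four-electron electrocyclic opening of 17 is reversible and gives dienylketene 18, whose isomer with the alkenyl group cis to the ketene is drained by thermal six-electron disrotatory electrocyclisation (C1'–C2') to dienone 19, and enolisation then gives phenol 20; this is how ring B closes. The closest known reaction is the Danheiser benzannulation in its diazoketone form, which with siloxyalkynes is an established route to 2-substituted resorcinol monosilyl ethers. No stereocentre is created in 20, since the sp3 ring carbons of 17 and 19 are transient, and C3, now insulated from every carbonyl group, is untouched under neutral conditions. The step needs one orientation in the [2+2] event and reaction at the alkyne and not at the prenyl alkene; the oxygen-polarised triple bond of 15 secures both, being far more nucleophilic at its alkyl-bearing carbon than the isolated trisubstituted alkene. The excess of 15 and the final heating serve to intercept all of 16 and to convert residual 17.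

Step 10
Reactants: 20 (3R)-2'-hydroxy-5,7-dimethoxy-3'-prenyl-4'-(triisopropylsilyloxy)isoflavan
Product: 21 (3R)-2'-(tert-butyldimethylsilyloxy)-5,7-dimethoxy-3'-prenyl-4'-(triisopropylsilyloxy)isoflavan
Conditions: t-BuMe2SiOSO2CF3, 2,6-lutidine, CH2Cl2, 0 °C to rt
Reagents that add atoms: tert-butyldimethylsilyl trifluoromethanesulfonate, CC(C)(C)[Si](C)(C)OS(=O)(=O)C(F)(F)F
Why: Silylation of a di-ortho-substituted phenol with a silyl triflate and a hindered base; capping the 2'-oxygen damps ring B as a nucleophile and removes the free ortho-prenylphenol before the acidic formylation.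

Step 11
Reactants: 21 (3R)-2'-(tert-butyldimethylsilyloxy)-5,7-dimethoxy-3'-prenyl-4'-(triisopropylsilyloxy)isoflavan
Product: 23 (3R)-2'-(tert-butyldimethylsilyloxy)-5,7-dimethoxy-3'-prenyl-4'-(triisopropylsilyloxy)isoflavan-8-carbaldehyde, via iminium chloride 22 (not isolated)
Conditions: POCl3, DMF, 0 °C to rt; then aq. NaOAc
Reagents that add atoms: N,N-dimethylformamide, CN(C)C=O (formyl carbon); water, O (aldehyde oxygen on hydrolysis of 22)
Why: Vilsmeier–Haack formylation of the trialkoxybenzene ring A, far more nucleophilic than the bis-silyloxy ring B; C8, flanked by one methoxy group and the tied-back ring oxygen, is less hindered than C6 between two methoxy groups, the same preference that governs electrophilic substitution of 5,7-dialkoxyflavans.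

Step 12
Reactants: 23 (3R)-2'-(tert-butyldimethylsilyloxy)-5,7-dimethoxy-3'-prenyl-4'-(triisopropylsilyloxy)isoflavan-8-carbaldehyde
Product: 24 (3R)-2'-(tert-butyldimethylsilyloxy)-7-hydroxy-5-methoxy-3'-prenyl-4'-(triisopropylsilyloxy)isoflavan-8-carbaldehyde
Conditions: MgI2·OEt2, toluene, 80 °C; then aq. NH4Cl
Reagents that add atoms: none
Why: Chelation-directed demethylation: magnesium bridges the formyl oxygen and the 7-methoxy oxygen and iodide attacks the methyl group, whereas the 5-methoxy group cannot chelate and the O1–C2 bond would require substitution at a beta-branched methylene; any silyl loss here is harmless because step 13 removes both silyl groups.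

Step 13
Reactants: 24 (3R)-2'-(tert-butyldimethylsilyloxy)-7-hydroxy-5-methoxy-3'-prenyl-4'-(triisopropylsilyloxy)isoflavan-8-carbaldehyde
Product: 25 (3R)-2',4',7-trihydroxy-5-methoxy-3'-prenylisoflavan-8-carbaldehyde
Conditions: Bu4NF, AcOH, THF, 0 °C
Reagents that add atoms: none
Why: Fluoride cleavage of both aryl silyl ethers under acetic acid buffering, which keeps the liberated phenoxides protonated and avoids acid near the ortho-prenylphenol; C3 is not affected.

## Compound list

1 | 2-hydroxy-4,6-dimethoxybenzaldehyde | COc1cc(O)c(C=O)c(OC)c1 | starting material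
2 | acrolein | C=CC=O | starting material
3 | 5,7-dimethoxy-2H-chromene-3-carbaldehyde | COc1cc(OC)cc2c1C=C(C=O)CO2 | intermediate
4 | 5,7-dimethoxy-2H-chromene-3-carboxylic acid | COc1cc(OC)cc2c1C=C(C(=O)O)CO2 | intermediate
5 | (3S)-5,7-dimethoxychroman-3-carboxylic acid | COc1cc(OC)cc2c1C[C@H](C(=O)O)CO2 | intermediate
6 | [(3R)-5,7-dimethoxychroman-3-yl]methanol | COc1cc(OC)cc2c1C[C@H](CO)CO2 | intermediate
7 | (3S)-5,7-dimethoxychroman-3-carbaldehyde | COc1cc(OC)cc2c1C[C@H](C=O)CO2 | intermediate (not isolated)
8 | (3E)-4-[(3R)-5,7-dimethoxychroman-3-yl]but-3-en-2-one | COc1cc(OC)cc2c1C[C@H](/C=C/C(C)=O)CO2 | intermediate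
9 | (5E)-6-[(3R)-5,7-dimethoxychroman-3-yl]-1,1,1-trifluorohex-5-ene-2,4-dione | COc1cc(OC)cc2c1C[C@H](/C=C/C(=O)CC(=O)C(F)(F)F)CO2 | intermediate (not isolated)
10 | (3E)-1-diazo-4-[(3R)-5,7-dimethoxychroman-3-yl]but-3-en-2-one | COc1cc(OC)cc2c1C[C@H](/C=C/C(=O)C=[N+]=[N-])CO2 | intermediate
11 | prenyl bromide (1-bromo-3-methylbut-2-ene) | CC(C)=CCBr | starting material
12 | ethynylmagnesium bromide | C#C[Mg]Br | starting material
13 | 5-methylhex-4-en-1-yne | C#CCC=C(C)C | intermediate
14 | lithium 5-methylhex-4-en-1-yn-1-olate | CC(C)=CCC#C[O-].[Li+] | intermediate (not isolated)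
15 | triisopropyl[(5-methylhex-4-en-1-yn-1-yl)oxy]silane | CC(C)=CCC#CO[Si](C(C)C)(C(C)C)C(C)C | intermediate
16 | (3E)-4-[(3R)-5,7-dimethoxychroman-3-yl]buta-1,3-dien-1-one | COc1cc(OC)cc2c1C[C@H](/C=C/C=C=O)CO2 | intermediate (not isolated)
17 | 4-{(E)-2-[(3R)-5,7-dimethoxychroman-3-yl]ethenyl}-2-prenyl-3-(triisopropylsilyloxy)cyclobut-2-en-1-one (both epimers at the ring sp3 carbon) | COc1cc(OC)cc2c1C[C@H](/C=C/C1C(=O)C(CC=C(C)C)=C1O[Si](C(C)C)(C(C)C)C(C)C)CO2 | intermediate (not isolated)
18 | (3E,5E)-6-[(3R)-5,7-dimethoxychroman-3-yl]-2-prenyl-3-(triisopropylsilyloxy)hexa-1,3,5-trien-1-one (ketene carbon and C5 cis across C3=C4) | COc1cc(OC)cc2c1C[C@H](/C=C/C=C(O[Si](C(C)C)(C(C)C)C(C)C)\C(CC=C(C)C)=C=O)CO2 | intermediate (not isolated)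
19 | 6-[(3R)-5,7-dimethoxychroman-3-yl]-2-prenyl-3-(triisopropylsilyloxy)cyclohexa-2,4-dien-1-one (both epimers at the ring sp3 carbon) | COc1cc(OC)cc2c1C[C@H](C1C=CC(O[Si](C(C)C)(C(C)C)C(C)C)=C(CC=C(C)C)C1=O)CO2 | intermediate (not isolated)
20 | (3R)-2'-hydroxy-5,7-dimethoxy-3'-prenyl-4'-(triisopropylsilyloxy)isoflavan | COc1cc(OC)cc2c1C[C@H](c1ccc(O[Si](C(C)C)(C(C)C)C(C)C)c(CC=C(C)C)c1O)CO2 | intermediate
21 | (3R)-2'-(tert-butyldimethylsilyloxy)-5,7-dimethoxy-3'-prenyl-4'-(triisopropylsilyloxy)isoflavan | COc1cc(OC)cc2c1C[C@H](c1ccc(O[Si](C(C)C)(C(C)C)C(C)C)c(CC=C(C)C)c1O[Si](C)(C)C(C)(C)C)CO2 | intermediate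
22 | 8-[(dimethyliminio)methyl] derivative of 21, chloride | COc1cc(OC)c(C=[N+](C)C)c2c1C[C@H](c1ccc(O[Si](C(C)C)(C(C)C)C(C)C)c(CC=C(C)C)c1O[Si](C)(C)C(C)(C)C)CO2.[Cl-] | intermediate (not isolated)
23 | (3R)-2'-(tert-butyldimethylsilyloxy)-5,7-dimethoxy-3'-prenyl-4'-(triisopropylsilyloxy)isoflavan-8-carbaldehyde | COc1cc(OC)c(C=O)c2c1C[C@H](c1ccc(O[Si](C(C)C)(C(C)C)C(C)C)c(CC=C(C)C)c1O[Si](C)(C)C(C)(C)C)CO2 | intermediate
24 | (3R)-2'-(tert-butyldimethylsilyloxy)-7-hydroxy-5-methoxy-3'-prenyl-4'-(triisopropylsilyloxy)isoflavan-8-carbaldehyde | COc1cc(O)c(C=O)c2c1C[C@H](c1ccc(O[Si](C(C)C)(C(C)C)C(C)C)c(CC=C(C)C)c1O[Si](C)(C)C(C)(C)C)CO2 | intermediate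
25 | (3R)-2',4',7-trihydroxy-5-methoxy-3'-prenylisoflavan-8-carbaldehyde | COc1cc(O)c(C=O)c2c1C[C@H](c1ccc(O)c(CC=C(C)C)c1O)CO2 | target

## Step count and least certain steps

Total: 13 steps. Longest linear sequence: 11 steps (1 to 25 through steps 1–6 and 9–13). The alkyne arm (steps 7–8) joins at step 9.

**Step 9 (key step).**
- What may go wrong: competing light absorption by ring A or by the product, leading to photodegradation; acylation of the product phenol by the vinylketene, which consumes both; incomplete thermal conversion of the cyclobutenone stage.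
- Fallback (from 10, back at 20): the ketene is generated without light. Silver-catalysed Wolff rearrangement of 10 in aqueous THF (AgOBz, Et3N) should give (3E)-4-[(3R)-5,7-dimethoxychroman-3-yl]but-3-enoic acid F1. Oxalyl chloride converts it into (3E)-4-[(3R)-5,7-dimethoxychroman-3-yl]but-3-enoyl chloride F2. Slow addition of Et3N to F2 and 15 in toluene at 80 °C generates 16 by dehydrochlorination, and 16 then runs through the same cycloaddition and electrocyclic sequence to 20.

**Step 3.**
- What may go wrong: insufficient enantioselectivity, or the opposite sense of induction with the ligand antipode first tried.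
- Fallback (from 4, back at 6): separation of covalent diastereomers. Hydrogenation of 4 over Pd/C gives racemic 5,7-dimethoxychroman-3-carboxylic acid F3. Pivaloyl chloride and Et3N convert it into the mixed pivalic anhydride F4, which acylates lithiated (4S)-4-benzyloxazolidin-2-one. The two imides are separated by chromatography or crystallisation: (4S)-4-benzyl-3-{[(3S)-5,7-dimethoxychroman-3-yl]carbonyl}oxazolidin-2-one F5 and its (3R)-diastereomer, (4S)-4-benzyl-3-{[(3R)-5,7-dimethoxychroman-3-yl]carbonyl}oxazolidin-2-one F6. Their configurations are to be assigned crystallographically. LiBH4 reduction of F5 gives 6 directly and returns the auxiliary.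

**Step 6.**
- What may go wrong: gamma-deprotonation of 8 at C3 by the amide base, followed by loss of configuration or vinylogous expulsion of the aryloxide (ring opening); incomplete trifluoroacetylation.
- Fallback (from 6, back at 10): the diazo group is brought in with the olefination reagent. Alcohol 6 is oxidised in the flask to 7 as in step 5 and treated with diethyl (3-diazo-2-oxopropyl)phosphonate F7, a known Horner–Wadsworth–Emmons reagent prepared in advance, under LiCl and i-Pr2NEt in MeCN. This gives 10 in one operation and avoids any strong base on the enone.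

**Step 8.**
- What may go wrong: base-induced isomerisation of the skipped enyne to allenic or conjugated isomers; incomplete oxygen transfer; hydrolysis of the ynol ether during isolation.
- Fallback (from 11, back at 14 and hence 15): Kowalski ester homologation. Palladium-catalysed ethoxycarbonylation of 11 (PdCl2(PPh3)2, CO, EtOH, Et3N) should give ethyl 4-methylpent-3-enoate F8. Addition of LiCHBr2 (from CH2Br2 and lithium 2,2,6,6-tetramethylpiperidide), then LiN(SiMe3)2 and n-BuLi, leads through the lithium enolate of 1,1-dibromo-5-methylhex-4-en-2-one F9 and its rearrangement to ynolate 14. Silylation as in step 8 gives 15.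

**Step 11.**
- What may go wrong: partial formylation at C6 instead of C8; addition of HCl to the prenyl alkene; loss of a silyl group under the acidic conditions followed by ring closure of the ortho-prenylphenol.
- Fallback (from 21, back at 23): halogenation and halogen–metal exchange in place of direct formylation. N-Bromosuccinimide (1 equiv, CH2Cl2, −78 °C) should brominate ring A at C8 to give (3R)-8-bromo-2'-(tert-butyldimethylsilyloxy)-5,7-dimethoxy-3'-prenyl-4'-(triisopropylsilyloxy)isoflavan F10. Its regiochemistry can be checked and a minor isomer removed at this stage. Exchange with n-BuLi in THF at −78 °C gives the 8-lithio derivative of 21, F11, and DMF then delivers 23 under non-acidic conditions.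

## Further compounds

F1 | step 9 | (3E)-4-[(3R)-5,7-dimethoxychroman-3-yl]but-3-enoic acid | COc1cc(OC)cc2c1C[C@H](/C=C/CC(=O)O)CO2
F2 | step 9 | (3E)-4-[(3R)-5,7-dimethoxychroman-3-yl]but-3-enoyl chloride | COc1cc(OC)cc2c1C[C@H](/C=C/CC(=O)Cl)CO2
F3 | step 3 | racemic 5,7-dimethoxychroman-3-carboxylic acid | COc1cc(OC)cc2c1CC(C(=O)O)CO2
F4 | step 3 | racemic 5,7-dimethoxychroman-3-carboxylic pivalic anhydride | COc1cc(OC)cc2c1CC(C(=O)OC(=O)C(C)(C)C)CO2
F5 | step 3 | (4S)-4-benzyl-3-{[(3S)-5,7-dimethoxychroman-3-yl]carbonyl}oxazolidin-2-one | COc1cc(OC)cc2c1C[C@H](C(=O)N1[C@@H](Cc3ccccc3)COC1=O)CO2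
F6 | step 3 | (4S)-4-benzyl-3-{[(3R)-5,7-dimethoxychroman-3-yl]carbonyl}oxazolidin-2-one | COc1cc(OC)cc2c1C[C@@H](C(=O)N1[C@@H](Cc3ccccc3)COC1=O)CO2
F7 | step 6 | diethyl (3-diazo-2-oxopropyl)phosphonate | CCOP(=O)(OCC)CC(=O)C=[N+]=[N-]
F8 | step 8 | ethyl 4-methylpent-3-enoate | CCOC(=O)CC=C(C)C
F9 | step 8 | lithium enolate of 1,1-dibromo-5-methylhex-4-en-2-one | CC(C)=CCC([O-])=C(Br)Br.[Li+]
F10 | step 11 | (3R)-8-bromo-2'-(tert-butyldimethylsilyloxy)-5,7-dimethoxy-3'-prenyl-4'-(triisopropylsilyloxy)isoflavan | COc1cc(OC)c(Br)c2c1C[C@H](c1ccc(O[Si](C(C)C)(C(C)C)C(C)C)c(CC=C(C)C)c1O[Si](C)(C)C(C)(C)C)CO2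
F11 | step 11 | 8-lithio derivative of 21 | COc1cc(OC)c([Li])c2c1C[C@H](c1ccc(O[Si](C(C)C)(C(C)C)C(C)C)c(CC=C(C)C)c1O[Si](C)(C)C(C)(C)C)CO2
A1 | alternative 1 | (3R)-3-[2,4-bis(methoxymethoxy)-3-prenylphenyl]-5,7-dimethoxychroman-2-one | COc1cc(OC)cc2c1C[C@H](c1ccc(OCOC)c(CC=C(C)C)c1OCOC)C(=O)O2
A2 | alternative 1 | 2-[2,4-bis(methoxymethoxy)-3-prenylphenyl]acetic acid | OC(=O)Cc1ccc(OCOC)c(CC=C(C)C)c1OCOC
A3 | alternative 1 | 3,5-dimethoxy-2-[(phenylsulfonyl)methyl]phenol | COc1cc(O)c(CS(=O)(=O)c2ccccc2)c(OC)c1
A4 | alternative 1 | 3,5-dimethoxy-6-methylidenecyclohexa-2,4-dien-1-one (ortho-quinone methide) | C=C1C(=O)C=C(OC)C=C1OC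
A5 | alternative 2 | cis-fused 1,3-dimethoxy-10-prenyl-9-(triisopropylsilyloxy)pterocarpan | COc1cc(OC)cc2c1[C@H]1[C@H](c3ccc(O[Si](C(C)C)(C(C)C)C(C)C)c(CC=C(C)C)c3O1)CO2
A6 | alternative 2 | 5,7-dimethoxy-2H-chromene | COc1cc(OC)cc2c1C=CCO2
A7 | alternative 2 | 6-iodo-2-prenyl-3-(triisopropylsilyloxy)phenol | Oc1c(I)ccc(O[Si](C(C)C)(C(C)C)C(C)C)c1CC=C(C)C
A8 | alternative 3 | 8-formyl-7-hydroxy-5-methoxy-2',4'-bis(methoxymethoxy)-3'-prenylisoflavan-2-ol (both anomers) | COc1cc(O)c(C=O)c2c1C[C@H](c1ccc(OCOC)c(CC=C(C)C)c1OCOC)C(O)O2
A9 | alternative 3 | 2,6-dihydroxy-4-methoxybenzaldehyde | COc1cc(O)c(C=O)c(O)c1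
A10 | alternative 3 | 2-[2,4-bis(methoxymethoxy)-3-prenylphenyl]prop-2-enal | C=C(C=O)c1ccc(OCOC)c(CC=C(C)C)c1OCOC
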